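# Proposed synthesis of CNP0482979.0 through an aryne–diarylfuran cycloaddition

## Numbering and labels

The three naphthalene units are called A, B and C, each numbered as 8-methoxynaphthalen-1-ol. Unit A is bonded through A2 to B2, and unit C through C2 to B4.

Compounds of the route (SMILES are in the list after the steps):

- 1 naphthalene-1,8-diol
- 2 8-methoxynaphthalen-1-ol
- 3 1-methoxy-8-(methoxymethoxy)naphthalene
- 4 the 2-lithio derivative of 3, formed in the flask
- 5 the 2-(pinacolboryl) derivative of 3
- 6 2,4-dibromofuran
- 7 the mono-coupled 4-bromo-2-naphthylfuran, formed in the flask
- 8 2,4-bis[8-methoxy-1-(methoxymethoxy)naphthalen-2-yl]furan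
- 9 3-methoxy-2-(trimethylsilyl)phenyl trifluoromethanesulfonate
- 10 3-methoxybenzyne, formed in the flask
- 11 the oxygen-bridged cycloadduct
- 12 the ring-opened bis(methoxymethyl) ether, formed in the flask
- 13 the target

## Analysis of the target

The target 13 (C33H26O6) is a fully aromatic trimer of 8-methoxynaphthalen-1-ol in which unit B is bonded through B2 to A2 and through B4 to C2. It contains no stereocentre and neither biaryl bond carries an axial descriptor, so configuration matters only in one transient intermediate of the route. Each unit has a free hydroxyl at C1 that is hydrogen-bonded to the peri methoxy group at C8, and the three hydroxyls must remain distinguishable from the three methyl ethers throughout. The free naphthols are electron-rich and prone to oxidation to quinones or coupled products, above all in basic aerated media, so they should be unveiled last. The difficulty is concentrated in unit B, a 1,2,4,8-tetrasubstituted naphthalene whose two aryl bonds sit next to a hydroxyl (B2) and in a peri-hindered position (B4), which makes cross-coupling on ring B itself unattractive. The route rests on the phenol ring of B, whose atoms B1 (OH), B2 (aryl), B3 (H), B4 (aryl), B4a and B8a reproduce a 2,4-diarylfuran (furan C5 = B1, C4 = B2, C3 = B3, C2 = B4, furan oxygen = the B1 oxygen) fused across the B4a–B8a bond of a 3-methoxybenzyne. Since units A and C are identical, one naphthyl building block serves for both.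

## Retrosynthetic reasoning

**13 to 11.** No carbon–carbon bond is cut in the first step back. The B1 hydroxyl of 13 is read as what is left of an oxygen bridge between B1 and B4, and the two outer hydroxyls are masked as methoxymethyl ethers. This leads to the oxygen-bridged dihydronaphthalene 11, with the ring-opened bis-ether 12 lying in between. Bridge opening and acetal cleavage are both triggered by acid and can share one operation. The forward reaction has to ionise the B4–O bond rather than the B1–O bond, so that the oxygen stays on B1.

**11 to 8 and 10.** The bonds B1–B8a and B4–B4a are cut. They join the phenol ring of B to its benzo ring, so this cut divides 11 into furan 8, which already carries both outer units, and aryne 10, which carries the B8 methoxy group. Cutting A2–B2 and B4–C2 instead would call for two hindered couplings on a naphthalene. The gain is a convergent, late construction of ring B in which one ring and two bonds form at once. In the forward direction the unsubstituted furan α-carbon must bond to the methoxy-flanked carbon of 10, which is set free in the flask from the silylaryl triflate 9.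

**8 to two molecules of 5 and 6.** The two furan–naphthyl bonds are cut. Both aryl groups are the same, so one boronate 5 serves twice. The bonds that later become A2–B2 and B4–C2 are thus made on an unhindered five-membered ring, by palladium-catalysed cross-coupling with dibromofuran 6. The mono-coupled bromofuran 7 is passed through on the way.

**5 to 3.** The carbon–boron bond is cut. The methoxymethoxy group of 3 directs metalation to C2, giving aryllithium 4, which is then borylated. The same group later protects the naphthol through the key step.

**3 to 2 to 1.** Two oxygen–carbon bonds are cut. Diol 1 is desymmetrised by a single methylation to 2, which fixes the hydroxyl/methoxy pattern of units A and C at the outset. The remaining hydroxyl is then protected to give 3.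

## Alternatives that were turned down

Alternative 1: The cut is made at A1–A2 and C1–C2, so that the phenol rings of both outer units are closed last on a finished ring B. In the precursor A1, ring B (as its B1 methoxymethyl ether) carries at B2 and B4 a 3-arylprop-2-enyl arm, and the aryl group of each arm bears a diethylcarbamoyl group flanked by a methoxy group. A lithium amide base would remove a proton from each doubly activated CH2 group. Each allyl anion would then acylate on its neighbouring amide with loss of the diethylamino group, giving the bis-naphthol A2.

- For it: every oxygen position is fixed by the building blocks, so no orientational question arises, and two rings form in one operation.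
- Against it: A1 needs a B core functionalised differently at B2 and B4 and two allyl–aryl bond constructions. The closure requires a cis arrangement across the double bond of each arm, which is reached only through the delocalised anion. A tertiary amide is a sluggish electrophile towards a stabilised, hindered carbanion. Both closures must succeed in the same molecule. The sequence would run to roughly ten or more steps.
- Comparison: on regiochemical certainty this alternative is stronger than the chosen route. The chosen route offers six steps, a bimolecular ring construction from three simple pieces, and no carbanion chemistry on a late, crowded intermediate.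

Alternative 2: The cut is made at the aryl–carbonyl bond A1–A8a of a tetralone form of unit A. In the N-methoxy-N-methylamide A3, bromine–lithium exchange on the 2-bromo-3-methoxyphenethyl chain would give an aryllithium that closes on the amide to the tetralone A4. A later dehydrogenation would make ring A aromatic.

- For it: this anionic cycliacylation is dependable, stops cleanly at the ketone, and leaves no doubt about where the oxygen sits.
- Against it: it builds only one of the three units. The B4–C2 bond must already be present in A3, so that hindered bond has to be made by cross-coupling between two naphthalenes. The amide α-hydrogen of A3 is activated by its aryl group and can be removed by the organolithium, which would block the closure. A4 still needs an oxidation-level correction in the presence of electron-rich rings. The identity of units A and C is not exploited. The sequence is linear and well beyond ten steps.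
- Comparison: it is as strong as or stronger than the chosen route on the predictability of the ring-forming step. The chosen route offers far better step economy and makes no biaryl bond on a naphthalene.

Alternative 3: The cut is made at B3–B4, closing the phenol ring of B by carbonyl chemistry. An alkoxide base would deprotonate the diarylmethane CH2 group of the enaminone A5. The extended enolate would add to the aminomethylene carbon, and elimination of the dimethylamino group would give the naphthol A6. A6 is the same compound as 12 of the present route.

- For it: it closes the same ring as the chosen route. The B1 oxygen comes from a ketone carbon, so the regiochemistry is certain. It arrives at the same penultimate compound.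
- Against it: A5 contains a diarylmethane unit, a hindered aryl ketone carrying the second naphthyl group, and an aminomethylene group, each of which must be installed at a crowded position. Its CH2 group is only weakly acidic, because the flanking aryl ketone is twisted out of conjugation by its two ortho substituents. The count is about nine or ten steps.
- Comparison: it is stronger on regiocontrol of ring B. The chosen route offers a six-step convergent assembly in which the only uncertain selectivity sits in one late step that has a known remedy.

Key step: step 5

Assumption: no axial configuration is specified for the two biaryl bonds, so they are treated as configurationally undefined, and 2,4-dibromofuran is taken as a purchasable building block that is used freshly purified.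

## Route

Step 1
Reactants: 1 naphthalene-1,8-diol
Product: 2 8-methoxynaphthalen-1-ol
Conditions: MeI (1.05 equiv), K2CO3 (1.1 equiv), acetone, rt, under argon
Reagents that add atoms: iodomethane, CI
Why: Williamson ether synthesis; the monoanion of the peri-diol is stabilised by an intramolecular hydrogen bond and forms easily, whereas the remaining hydroxyl of 2 is hydrogen-bonded to the new methoxy group and is far less acidic, so alkylation should stop at the monoether.

Step 2
Reactants: 2 8-methoxynaphthalen-1-ol
Product: 3 1-methoxy-8-(methoxymethoxy)naphthalene
Conditions: NaH, MOMCl, DMF, 0 °C to rt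
Reagents that add atoms: chloromethyl methyl ether, COCCl
Why: Irreversible deprotonation with NaH breaks the peri hydrogen bond and the naphthoxide is alkylated by the reactive α-chloro ether (Williamson-type acetal formation); the acetal serves both as protecting group and as directing group for step 3.

Step 3
Reactants: 3 1-methoxy-8-(methoxymethoxy)naphthalene
Product: 5 2-[8-methoxy-1-(methoxymethoxy)naphthalen-2-yl]-4,4,5,5-tetramethyl-1,3,2-dioxaborolane, via aryllithium 4 (not isolated)
Conditions: n-BuLi, TMEDA, Et2O, 0 °C to rt; then i-PrOBpin, −78 °C to rt; aq. NH4Cl
Reagents that add atoms: 2-isopropoxy-4,4,5,5-tetramethyl-1,3,2-dioxaborolane, CC(C)OB1OC(C)(C)C(C)(C)O1 (n-butyllithium, [Li]CCCC, supplies only the lithium of intermediate 4)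
Why: Directed ortho-metalation; the bidentate methoxymethoxy group is a stronger director than the methyl ether and its only free ortho position is C2, the peri position being occupied, so lithiation should occur at C2. Trapping with the isopropoxy boronate gives the pinacol ester directly, and the buffered work-up spares the acetal.

Step 4
Reactants: 5 2-[8-methoxy-1-(methoxymethoxy)naphthalen-2-yl]-4,4,5,5-tetramethyl-1,3,2-dioxaborolane (2.4 equiv); 6 2,4-dibromofuran
Product: 8 2,4-bis[8-methoxy-1-(methoxymethoxy)naphthalen-2-yl]furan, via monocoupled bromofuran 7 (not isolated)
Conditions: Pd(OAc)2 (5 mol%), SPhos (10 mol%), K3PO4, toluene/H2O, 80 °C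
Reagents that add atoms: none
Why: Twofold Suzuki–Miyaura coupling; oxidative addition should take the α C–Br bond of 6 first (giving 7) and then the β C–Br bond, and because both aryl groups are identical the order has no consequence. The electron-rich biarylphosphine ligand is suited to ortho-alkoxy boronates, and the mild basic medium leaves the acetals intact.

Step 5
Reactants: 8 2,4-bis[8-methoxy-1-(methoxymethoxy)naphthalen-2-yl]furan; 9 3-methoxy-2-(trimethylsilyl)phenyl trifluoromethanesulfonate (2 equiv, added slowly)
Product: 11 rac-(1S,4R)-5-methoxy-1,3-bis[8-methoxy-1-(methoxymethoxy)naphthalen-2-yl]-1,4-dihydro-1,4-epoxynaphthalene, via 3-methoxybenzyne 10 (not isolated)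
Conditions: CsF (4 equiv), MeCN/THF, rt to 40 °C
Reagents that add atoms: none
Why: Fluoride attacks the silicon of 9 and the resulting aryl anion expels triflate to give aryne 10, which adds across furan C2 and C5 of 8 in a concerted, suprafacial [4+2] cycloaddition; the closest known reaction type is the aryne–furan Diels–Alder reaction that gives 1,4-epoxy-1,4-dihydronaphthalenes. The ring closed is the six-membered carbocycle B1–B2–B3–B4–B4a–B8a, formed by intermolecular cycloaddition in which both new bonds (B1–B8a and B4–B4a) are made in the same step and the furan oxygen remains as the B1–O–B4 bridge. The two new stereocentres, B1 and B4, arise together and their cis relation is imposed by the oxygen bridge; the aryne has no faces and the two faces of the furan are enantiotopic, so 11 should form as a racemate. The selectivity the step needs is orientational: the unsubstituted furan C5 must bond to the methoxy-flanked aryne carbon and the naphthyl-bearing C2 to the remote one. What secures this in the substrate is steric, because in the opposite orientation the ortho-substituted naphthyl group on the new quaternary bridgehead would be pressed against the peri methoxy group. The inductive polarisation of 10 works against it, since the more nucleophilic furan terminus C5 is electronically matched with the remote aryne carbon, so some addition in the opposite orientation is to be expected and the mixture would be separated by chromatography here or after step 6. The furan is by far the best diene present, and the naphthalene rings, the acetals and the methyl ethers should be inert to the aryne and to CsF.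

Step 6
Reactants: 11 rac-(1S,4R)-5-methoxy-1,3-bis[8-methoxy-1-(methoxymethoxy)naphthalen-2-yl]-1,4-dihydro-1,4-epoxynaphthalene
Product: 13 2,4-bis(1-hydroxy-8-methoxynaphthalen-2-yl)-8-methoxynaphthalen-1-ol, via bis-MOM naphthol 12 (not isolated)
Conditions: conc. HCl, MeOH/THF (degassed), rt to 45 °C, under argon
Reagents that add atoms: none
Why: Acid-catalysed isomerisation of a 1,4-epoxy-1,4-dihydronaphthalene to a 1-naphthol combined with acetal cleavage; protonation of the bridge and ionisation of the B4–O bond gives a cation that is tertiary, allylic and doubly benzylic, and loss of the B1 proton aromatises ring B with the oxygen left on B1 (12). The same acid then transfers both methoxymethyl groups to methanol, the methyl ethers are untouched, and both stereocentres of 11 disappear on aromatisation.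

## Compound list

1 | naphthalene-1,8-diol | Oc1cccc2cccc(O)c12 | starting material
2 | 8-methoxynaphthalen-1-ol | COc1cccc2cccc(O)c12 | intermediate
3 | 1-methoxy-8-(methoxymethoxy)naphthalene | COCOc1cccc2cccc(OC)c12 | intermediate
4 | [8-methoxy-1-(methoxymethoxy)naphthalen-2-yl]lithium (formed in the flask) | [Li]c1ccc2cccc(OC)c2c1OCOC | intermediate
5 | 2-[8-methoxy-1-(methoxymethoxy)naphthalen-2-yl]-4,4,5,5-tetramethyl-1,3,2-dioxaborolane | CC1(C)OB(OC1(C)C)c1ccc2cccc(OC)c2c1OCOC | intermediate
6 | 2,4-dibromofuran | Brc1cc(Br)co1 | starting material
7 | 4-bromo-2-[8-methoxy-1-(methoxymethoxy)naphthalen-2-yl]furan (formed in the flask) | COCOc1c(ccc2cccc(OC)c12)-c1cc(Br)co1 | intermediate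
8 | 2,4-bis[8-methoxy-1-(methoxymethoxy)naphthalen-2-yl]furan | COCOc1c(ccc2cccc(OC)c12)-c1cc(-c2ccc3cccc(OC)c3c2OCOC)co1 | intermediate
9 | 3-methoxy-2-(trimethylsilyl)phenyl trifluoromethanesulfonate | COc1cccc(OS(=O)(=O)C(F)(F)F)c1[Si](C)(C)C | starting material
10 | 3-methoxybenzyne (1-methoxycyclohexa-1,3-dien-5-yne; formed in the flask) | COC1=CC=CC#C1 | intermediate
11 | rac-(1S,4R)-5-methoxy-1,3-bis[8-methoxy-1-(methoxymethoxy)naphthalen-2-yl]-1,4-dihydro-1,4-epoxynaphthalene (bridgeheads cis through the oxygen bridge; one enantiomer drawn) | COCOc1c(ccc2cccc(OC)c12)[C@@]34C=C(c5ccc6cccc(OC)c6c5OCOC)[C@@H](O3)c3c(OC)cccc34 | intermediate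
12 | 8-methoxy-2,4-bis[8-methoxy-1-(methoxymethoxy)naphthalen-2-yl]naphthalen-1-ol (formed in the flask) | COCOc1c(ccc2cccc(OC)c12)-c1cc(-c2ccc3cccc(OC)c3c2OCOC)c(O)c2c(OC)cccc12 | intermediate
13 | 2,4-bis(1-hydroxy-8-methoxynaphthalen-2-yl)-8-methoxynaphthalen-1-ol | COc1cccc2ccc(-c3cc(-c4ccc5cccc(OC)c5c4O)c4cccc(OC)c4c3O)c(O)c12 | target

## Step count and least certain steps

Total step count: 6. Longest linear sequence: 6 steps (1 to 13); compounds 6 and 9 are bought.

**Key step, step 5.** The likeliest failure is addition in the wrong orientation. The polarisation of the methoxy-substituted aryne and the higher nucleophilicity of the unsubstituted furan α-carbon both favour bonding of that carbon to the aryne carbon remote from the methoxy group, and only steric repulsion opposes this.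

Fallback: setting out from furan 8, the aryne partner would be changed to 3-(4,4,5,5-tetramethyl-1,3,2-dioxaborolan-2-yl)benzyne F1. F1 would be generated in the presence of 8 at −78 °C with i-PrMgCl·LiCl in Et2O/THF, by iodine–magnesium exchange and loss of triflate from the reagent 2-iodo-6-(4,4,5,5-tetramethyl-1,3,2-dioxaborolan-2-yl)phenyl trifluoromethanesulfonate, SMILES CC1(C)OB(OC1(C)C)c1cccc(I)c1OS(=O)(=O)C(F)(F)F. Boron is a σ-donor, so the aryne carbon next to it is the electrophilic one, and the boryl group is also the bulky one. Electronic and steric effects then both send the unsubstituted furan α-carbon to the boron-flanked aryne carbon, the orientation known for 3-borylbenzynes and 2-substituted furans. The cycloaddition would give the boronate 2-{5,7-bis[8-methoxy-1-(methoxymethoxy)naphthalen-2-yl]-5,8-dihydro-5,8-epoxynaphthalen-1-yl}-4,4,5,5-tetramethyl-1,3,2-dioxaborolane F2. Oxidation of F2 with NaBO3·4H2O in THF/H2O would give the phenol 5,7-bis[8-methoxy-1-(methoxymethoxy)naphthalen-2-yl]-5,8-dihydro-5,8-epoxynaphthalen-1-ol F3. Methylation of F3 with MeI and K2CO3 in acetone would return to the route at cycloadduct 11. The detour through F1, F2 and F3 costs two extra steps.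

**Step 4.** Protodeboronation of the electron-rich ortho-alkoxy boronate may outrun the slower second coupling at the β C–Br bond, and the dibromofuran may decompose on heating.

Fallback: setting out from boronate 5 and aryllithium 4, the furan would be assembled stepwise from 3-bromofuran with the polarity of the second coupling inverted. Suzuki–Miyaura coupling of 5 with 3-bromofuran under the conditions of step 4 would give 3-[8-methoxy-1-(methoxymethoxy)naphthalen-2-yl]furan F4. Iridium-catalysed C–H borylation of F4 with B2pin2, [Ir(OMe)(cod)]2 and 4,4'-di-tert-butyl-2,2'-bipyridine in THF at rt, which takes the less hindered α-position of a 3-substituted furan, would give 2-{4-[8-methoxy-1-(methoxymethoxy)naphthalen-2-yl]furan-2-yl}-4,4,5,5-tetramethyl-1,3,2-dioxaborolane F5. Quenching aryllithium 4 with I2 would give 2-iodo-8-methoxy-1-(methoxymethoxy)naphthalene F6. Suzuki–Miyaura coupling of F5 with F6 would return to the route at furan 8. The new compounds on this path are F4, F5 and F6.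

**Step 3.** Metalation may be incomplete or may partly take the position next to the methyl ether, and the boronate may lose boron on purification.

Fallback: setting out from naphthol 2, the ring position would be fixed by halogenation instead of metalation. Amine-mediated ortho-bromination with NBS and catalytic i-Pr2NH in CH2Cl2 would give 2-bromo-8-methoxynaphthalen-1-ol F7. Protection of F7 with NaH and MOMCl would give 2-bromo-8-methoxy-1-(methoxymethoxy)naphthalene F8. Miyaura borylation of F8 with B2pin2, Pd(dppf)Cl2 and KOAc in dioxane at 80 °C would return to the route at boronate 5. The new compounds on this path are F7 and F8.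

**Step 6.** Ionisation may occur at the wrong bridgehead and be followed by aryl migration. This is possible because the B8 methoxy group lies ortho to B8a and so stabilises a cation at B1. Air oxidation of the electron-rich trinaphthol during prolonged acid treatment, or incomplete acetal cleavage, may also erode the outcome.

Fallback: setting out from cycloadduct 11, the two events would be separated and run under aprotic conditions. Catalytic BF3·OEt2 in CH2Cl2 at −78 to −20 °C would open the bridge under kinetic control, with no nucleophilic solvent present, so that naphthol 12 is isolated. ZnBr2 with propane-1-thiol in CH2Cl2 at 0 °C would then remove the acetals and return to the route at target 13. This path makes no compound outside the compound list, which is recorded as F0.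

## Further compounds

F1 | step 5 | 2-(cyclohexa-1,3-dien-5-yn-1-yl)-4,4,5,5-tetramethyl-1,3,2-dioxaborolane (3-(pinacolboryl)benzyne; formed in the flask) | CC1(C)OB(OC1(C)C)C1=CC=CC#C1
F2 | step 5 | 2-{5,7-bis[8-methoxy-1-(methoxymethoxy)naphthalen-2-yl]-5,8-dihydro-5,8-epoxynaphthalen-1-yl}-4,4,5,5-tetramethyl-1,3,2-dioxaborolane (racemic, bridgeheads cis, one enantiomer drawn) | COCOc1c(ccc2cccc(OC)c12)[C@@]34C=C(c5ccc6cccc(OC)c6c5OCOC)[C@@H](O3)c3c(B5OC(C)(C)C(C)(C)O5)cccc34
F3 | step 5 | 5,7-bis[8-methoxy-1-(methoxymethoxy)naphthalen-2-yl]-5,8-dihydro-5,8-epoxynaphthalen-1-ol (racemic, bridgeheads cis, one enantiomer drawn) | COCOc1c(ccc2cccc(OC)c12)[C@@]34C=C(c5ccc6cccc(OC)c6c5OCOC)[C@@H](O3)c3c(O)cccc34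
F4 | step 4 | 3-[8-methoxy-1-(methoxymethoxy)naphthalen-2-yl]furan | COCOc1c(ccc2cccc(OC)c12)-c1ccoc1
F5 | step 4 | 2-{4-[8-methoxy-1-(methoxymethoxy)naphthalen-2-yl]furan-2-yl}-4,4,5,5-tetramethyl-1,3,2-dioxaborolane | COCOc1c(ccc2cccc(OC)c12)-c1coc(c1)B1OC(C)(C)C(C)(C)O1
F6 | step 4 | 2-iodo-8-methoxy-1-(methoxymethoxy)naphthalene | COCOc1c(I)ccc2cccc(OC)c12
F7 | step 3 | 2-bromo-8-methoxynaphthalen-1-ol | COc1cccc2ccc(Br)c(O)c12
F8 | step 3 | 2-bromo-8-methoxy-1-(methoxymethoxy)naphthalene | COCOc1c(Br)ccc2cccc(OC)c12
F0 | step 6 | none | none
A1 | alternative 1 | 2,4-bis{3-[2-(diethylcarbamoyl)-3-methoxyphenyl]prop-2-en-1-yl}-8-methoxy-1-(methoxymethoxy)naphthalene | COc1cccc2c(CC=Cc3cccc(OC)c3C(=O)N(CC)CC)cc(CC=Cc3cccc(OC)c3C(=O)N(CC)CC)c(OCOC)c12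
A2 | alternative 1 | 2,4-bis(1-hydroxy-8-methoxynaphthalen-2-yl)-8-methoxy-1-(methoxymethoxy)naphthalene | COc1cccc2ccc(-c3cc(-c4ccc5cccc(OC)c5c4O)c4cccc(OC)c4c3OCOC)c(O)c12
A3 | alternative 2 | 4-(2-bromo-3-methoxyphenyl)-N-methoxy-N-methyl-2-{8-methoxy-1-(methoxymethoxy)-4-[8-methoxy-1-(methoxymethoxy)naphthalen-2-yl]naphthalen-2-yl}butanamide (racemic) | COc1cccc(CCC(C(=O)N(C)OC)c3cc(-c4ccc5cccc(OC)c5c4OCOC)c4cccc(OC)c4c3OCOC)c1Br
A4 | alternative 2 | 8-methoxy-2-{8-methoxy-1-(methoxymethoxy)-4-[8-methoxy-1-(methoxymethoxy)naphthalen-2-yl]naphthalen-2-yl}-3,4-dihydronaphthalen-1(2H)-one (racemic) | COc1cccc2CCC(c3cc(-c4ccc5cccc(OC)c5c4OCOC)c4cccc(OC)c4c3OCOC)C(=O)c12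
A5 | alternative 3 | 3-(dimethylamino)-1-(2-methoxy-6-{[8-methoxy-1-(methoxymethoxy)naphthalen-2-yl]methyl}phenyl)-2-[8-methoxy-1-(methoxymethoxy)naphthalen-2-yl]prop-2-en-1-one | COc1cccc(Cc2ccc3cccc(OC)c3c2OCOC)c1C(=O)C(=CN(C)C)c1ccc2cccc(OC)c2c1OCOC
A6 | alternative 3 | 8-methoxy-2,4-bis[8-methoxy-1-(methoxymethoxy)naphthalen-2-yl]naphthalen-1-ol | COCOc1c(ccc2cccc(OC)c12)-c1cc(-c2ccc3cccc(OC)c3c2OCOC)c(O)c2c(OC)cccc12
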